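The bay bond C4–C4a of the phenanthrene is treated as the C=C of a cyclohexenone: C3 is its ketone, the ring-E benzylic carbon C4 its acidic α-carbon, C4a the carbonyl of a 6-methoxy-1-tetralone (rings A and B), and C2 the only free α-carbon, later the chlorine site. One transannular aldol condensation then closes ring C and cuts the 16-membered ring down to the 12-membered ring through rings A, D and E. Its precursor is a bis-MOM macrocyclic 1,5-diketone: a tetralone whose C10a carries a 3-oxobutyl chain ending on ring E, with the ring A–ring D biaryl bond and the ring D–ring E ethano bridge in place.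

Key step: step 16

Remarks. Locants C1–C10a are the phenanthrene positions of the target throughout (C4a = tetralone C1, C10a = tetralone C2). Ring A carries OMe, ring C becomes the chlorophenol, ring D sits on C6, ring E on C4. In the macrocycles, ring D is a 3-chloro-6-(methoxymethoxy)-1,2-phenylene (C1 on C6, C2 on the ethano bridge) and ring E a 4-(methoxymethoxy)-1,3-phenylene (C1 on the bridge, C3 on C4).

Assumption: every compound with a stereocentre at C10a is racemic and the biaryl bonds are not configurationally fixed, in line with the target, which has no stereodescriptor.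

Design change: a removable ester on C10a (methyl, later allyl) makes the macrocyclic Michael addition a soft-enolate reaction and shields the tetralone during the Grignard step; it is taken off before the key step, so the aldol precursor 20 is the plain C10a–H diketone.

**Step 1**
Reactants: 1 6-methoxy-1-tetralone
Product: 2 7-bromo-6-methoxy-1-tetralone
Conditions: NBS (1.05 equiv), MeCN, 0 °C to rt; chromatography to remove the 5-bromo isomer
Reagents that add atoms: N-bromosuccinimide, BrN1C(=O)CCC1=O
Why: Electrophilic aromatic bromination goes ortho to the methoxy group, and since both ortho positions (C5 and C7) are open the C7 bromide has to be separated from its C5 regioisomer.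

**Step 2**
Reactants: 3 2-bromo-3-hydroxybenzaldehyde
Product: 4 2-bromo-6-chloro-3-hydroxybenzaldehyde
Conditions: NCS (1.05 equiv), TsOH·H2O (10 mol %), MeCN, rt to 45 °C
Reagents that add atoms: N-chlorosuccinimide, ClN1C(=O)CCC1=O
Why: Electrophilic aromatic chlorination of the phenol should go para to OH (C6), as in the para-halogenation of 3-hydroxybenzaldehyde, because one ortho site carries bromine and the other is the least reactive position.

**Step 3**
Reactants: 4 2-bromo-6-chloro-3-hydroxybenzaldehyde
Product: 5 2-bromo-6-chloro-3-(methoxymethoxy)benzaldehyde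
Conditions: MOMCl (1.5 equiv), iPr2NEt (2 equiv), CH2Cl2, 0 °C to rt
Reagents that add atoms: chloromethyl methyl ether, COCCl
Why: O-Alkylation of the phenol gives a MOM ether that withstands all later basic, organometallic and palladium steps and can be cleaved by acid without touching the methyl ether.

**Step 4**
Reactants: 5 2-bromo-6-chloro-3-(methoxymethoxy)benzaldehyde
Product: 6 2-bromo-4-chloro-3-ethenyl-1-(methoxymethoxy)benzene
Conditions: Ph3PCH3Br (1.3 equiv), KOtBu (1.25 equiv), THF, 0 °C to rt
Reagents that add atoms: methyltriphenylphosphonium bromide, C[P+](c1ccccc1)(c1ccccc1)c1ccccc1.[Br-]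
Why: Wittig methylenation of the aryl aldehyde gives the styrene needed for the later Heck reaction and removes the aldehyde before it can meet the enolizable tetralone under base.

**Step 5**
Reactants: 2 7-bromo-6-methoxy-1-tetralone; 6 2-bromo-4-chloro-3-ethenyl-1-(methoxymethoxy)benzene
Product: 8 7-[3-chloro-2-ethenyl-6-(methoxymethoxy)phenyl]-6-methoxy-3,4-dihydronaphthalen-1(2H)-one, via pinacol boronate 7 (not isolated)
Conditions: B2pin2 (1.1 equiv), KOAc (3 equiv), PdCl2(dppf) (3 mol %), 1,4-dioxane, 90 °C; then 6 (0.9 equiv), aq. K3PO4 (3 equiv), PdCl2(dppf) (3 mol %), 95 °C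
Reagents that add atoms: none
Why: Miyaura borylation of 2 and Suzuki–Miyaura coupling in the same pot join ring A to ring D at the C–Br bond of 6, whose C–Cl bond should not undergo oxidative addition with this catalyst.

**Step 6**
Reactants: 8 7-[3-chloro-2-ethenyl-6-(methoxymethoxy)phenyl]-6-methoxy-3,4-dihydronaphthalen-1(2H)-one
Product: 9 methyl 7-[3-chloro-2-ethenyl-6-(methoxymethoxy)phenyl]-6-methoxy-1-oxo-1,2,3,4-tetrahydronaphthalene-2-carboxylate (racemic)
Conditions: NaH (2.5 equiv), (MeO)2CO (5 equiv), THF, reflux; aq. NH4Cl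
Reagents that add atoms: dimethyl carbonate, COC(=O)OC
Why: Claisen-type C-acylation of the tetralone enolate, the only enolizable site in 8, is driven by deprotonation of the β-keto ester formed and turns C10a into a soft pronucleophile for step 14.

**Step 7**
Reactants: 10 2-hydroxyphenylacetic acid
Product: 11 2-(5-bromo-2-hydroxyphenyl)acetic acid
Conditions: NBS (1.0 equiv), MeCN, 0 °C
Reagents that add atoms: N-bromosuccinimide, BrN1C(=O)CCC1=O
Why: Electrophilic aromatic bromination of the phenol should go para to OH, which places the handle for the ethano bridge on the later ring E.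

**Step 8**
Reactants: 11 2-(5-bromo-2-hydroxyphenyl)acetic acid
Product: 12 2-(5-bromo-2-hydroxyphenyl)-N-methoxy-N-methylacetamide
Conditions: MeNHOMe·HCl (1.3 equiv), EDC·HCl (1.3 equiv), HOBt (1.3 equiv), iPr2NEt (3 equiv), CH2Cl2, 0 °C to rt
Reagents that add atoms: N,O-dimethylhydroxylamine hydrochloride, CNOC.Cl
Why: Carbodiimide-mediated amide coupling gives the Weinreb amide, and any benzofuranone formed from the activated acid and the free phenol is opened by the amine to the same product.

**Step 9**
Reactants: 12 2-(5-bromo-2-hydroxyphenyl)-N-methoxy-N-methylacetamide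
Product: 13 2-[5-bromo-2-(methoxymethoxy)phenyl]-N-methoxy-N-methylacetamide
Conditions: MOMCl (1.5 equiv), iPr2NEt (2 equiv), CH2Cl2, 0 °C to rt
Reagents that add atoms: chloromethyl methyl ether, COCCl
Why: O-Alkylation of the phenol installs the same acid-labile MOM ether as on ring D, so both come off together in the last step.

**Step 10**
Reactants: 9 methyl 7-[3-chloro-2-ethenyl-6-(methoxymethoxy)phenyl]-6-methoxy-1-oxo-1,2,3,4-tetrahydronaphthalene-2-carboxylate; 13 2-[5-bromo-2-(methoxymethoxy)phenyl]-N-methoxy-N-methylacetamide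
Product: 14 methyl 7-[3-chloro-2-[(E)-2-[3-[2-[methoxy(methyl)amino]-2-oxoethyl]-4-(methoxymethoxy)phenyl]ethenyl]-6-(methoxymethoxy)phenyl]-6-methoxy-1-oxo-1,2,3,4-tetrahydronaphthalene-2-carboxylate (racemic)
Conditions: Pd(OAc)2 (5 mol %), P(o-tol)3 (15 mol %), Et3N (3 equiv), DMF, 100 °C
Reagents that add atoms: none
Why: In this Mizoroki–Heck reaction the arylpalladium species from 13 adds to the unsubstituted terminus of the styrene and syn β-hydride elimination should give the E-stilbene, while the aryl chloride stays inert with this ligand.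

**Step 11**
Reactants: 14 the E-stilbene of step 10
Product: 15 methyl 7-[3-chloro-2-[2-[3-[2-[methoxy(methyl)amino]-2-oxoethyl]-4-(methoxymethoxy)phenyl]ethyl]-6-(methoxymethoxy)phenyl]-6-methoxy-1-oxo-1,2,3,4-tetrahydronaphthalene-2-carboxylate (racemic)
Conditions: KO2C–N=N–CO2K (10 equiv, in portions), AcOH (20 equiv), MeOH/THF, rt to 40 °C
Reagents that add atoms: none
Why: Diimide reduction transfers two hydrogens in a concerted syn fashion to the stilbene C=C only, leaving Ar–Cl, N–O and C=O bonds alone, and no sulfonyl hydrazide is present that could condense with the keto ester.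

**Step 12**
Reactants: 15 the bibenzyl methyl ester of step 11
Product: 16 prop-2-enyl 7-[3-chloro-2-[2-[3-[2-[methoxy(methyl)amino]-2-oxoethyl]-4-(methoxymethoxy)phenyl]ethyl]-6-(methoxymethoxy)phenyl]-6-methoxy-1-oxo-1,2,3,4-tetrahydronaphthalene-2-carboxylate (racemic)
Conditions: allyl alcohol (10 equiv), DMAP (30 mol %), 4 Å MS, toluene, 110 °C
Reagents that add atoms: allyl alcohol, C=CCO
Why: DMAP-catalysed transesterification is specific for enolizable β-keto esters (exchange through an acylketene), so the amide and the ethers stay untouched and the ester becomes removable under neutral conditions.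

**Step 13**
Reactants: 16 the allyl β-keto ester of step 12
Product: 17 prop-2-enyl 7-[3-chloro-6-(methoxymethoxy)-2-[2-[4-(methoxymethoxy)-3-(2-oxobut-3-enyl)phenyl]ethyl]phenyl]-6-methoxy-1-oxo-1,2,3,4-tetrahydronaphthalene-2-carboxylate (racemic; used at once)
Conditions: CH2=CHMgBr (3.2 equiv), THF, −40 to 0 °C; inverse quench into cold aq. NH4Cl
Reagents that add atoms: vinylmagnesium bromide, C=C[Mg]Br
Why: In this Weinreb ketone synthesis the first equivalent of Grignard reagent turns the β-keto ester into its magnesium enolate, which shields the C4a ketone and the ester, and the amide then takes up one vinyl group as a stable chelate that releases the vinyl ketone only on quench.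

**Step 14**
Reactants: 17 the vinyl ketone of step 13
Product: 18 16-membered macrocyclic 1,5-diketone in which C10a carries a prop-2-enyl carboxylate and is linked through C1H2–C2H2–C3(=O)–C4H2 to ring E; bis-MOM (racemic)
Conditions: Cs2CO3 (0.3 equiv), MeCN, 2 mM (slow addition of 17), rt
Reagents that add atoms: none
Why: Intramolecular Michael addition (16-endo-trig) of the cesium enolate of the β-keto ester, formed selectively because this unit is far more acidic than the benzylic ketone, closes the macrocycle, and the new quaternary C10a centre is set without control (racemate).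

**Step 15**
Reactants: 18 the macrocyclic allyl keto ester of step 14
Product: 20 16-membered macrocyclic tetralone 1,5-diketone with C10a–H; bis-MOM (racemic), via keto acid 19 (not isolated)
Conditions: Pd(OAc)2 (5 mol %), PPh3 (20 mol %), HCO2H (3 equiv), Et3N (4 equiv), THF, rt to 40 °C
Reagents that add atoms: none
Why: In this Tsuji deallylation–decarboxylation zerovalent palladium ionizes the allyl ester, formate reduces the allyl unit to propene, and β-keto acid 19 loses CO2 in a buffered medium that is not basic enough to start the aldol reaction.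

**Step 16**
Reactants: 20 the macrocyclic 1,5-diketone of step 15
Product: 22 macrocyclic 7-methoxy-1,9,10,10a-tetrahydrophenanthren-3(2H)-one with ring E on C4 and ring D on C6; bis-MOM (racemic), via ketol 21 (not isolated)
Conditions: KOH (0.5 equiv, 1 M aq.), MeOH/THF (2:1), 10 mM, 60 °C
Reagents that add atoms: none
Why: Hydroxide reversibly deprotonates the most acidic carbon, the ring-E benzylic C4 next to the C3 ketone, and this enolate adds across the ring to the tetralone carbonyl C4a to give ketol 21, which loses water by an E1cB step to the conjugated tetrasubstituted enone and so drains all equilibria. The closest known reaction is the aldol-condensation half of the Robinson annulation of 2-(3-oxobutyl)-6-methoxy-1-tetralones to tetrahydrophenanthrenones, run here as a transannular aldol condensation. Ring C closes in a 6-(enolendo)-exo-trig mode, and the 12-membered ring needs no closure of its own because it is what remains of the 16-membered ring once C4 and C4a are joined. No new stereocentre survives: the C4 and C4a centres of 21 vanish on dehydration, and racemic C10a is erased on later aromatization. The step needs one enolate to pair with one carbonyl, and the substrate secures this because C4–C4a is the only pairing that gives a six-membered ring, whereas C2 to C4a or C10a to C3 would give cyclobutanols that revert. Retro-Michael opening at C1–C10a is the main competitor and is disfavoured because it would expel an unstabilized tetralone enolate.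

**Step 17**
Reactants: 22 the macrocyclic enone of step 16
Product: 24 2,2-dichloro derivative of 22 (racemic), via monochloride 23 (not isolated)
Conditions: LiN(SiMe3)2 (1.1 equiv), THF, −78 °C, then NCS (1.1 equiv); again LiN(SiMe3)2 (1.2 equiv), then NCS (1.3 equiv), −78 to −30 °C; aq. NH4Cl
Reagents that add atoms: N-chlorosuccinimide, ClN1C(=O)CCC1=O
Why: Kinetic deprotonation of the enone by the hindered amide occurs at the α′-carbon C2 and the cross-conjugated lithium enolate is chlorinated by NCS (enolate α-chlorination); the more acidic C2–H of 23 is removed in the second cycle, so both chlorines end on C2 while the arenes should not react at this temperature.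

**Step 18**
Reactants: 24 the 2,2-dichloro enone of step 17
Product: 26 macrocyclic 2-chloro-7-methoxy-9,10-dihydrophenanthren-3-ol; bis-MOM, via chlorodienone 25 (not isolated)
Conditions: LiCl (5 equiv), Li2CO3 (3 equiv), DMF, 110 °C; dilute acid work-up
Reagents that add atoms: none
Why: Dehydrochlorination of the α,α-dichloro ketone across C1–C2 (E2) gives cross-conjugated chlorodienone 25, which tautomerizes by loss of the C10a proton to the aromatic 2-chlorophenol and thereby erases the C10a stereocentre.

**Step 19**
Reactants: 26 the dihydrophenanthrenol of step 18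
Product: 27 macrocyclic 2-chloro-7-methoxyphenanthren-3-ol; bis-MOM
Conditions: DDQ (1.1 equiv), 1,4-dioxane, rt to 50 °C
Reagents that add atoms: none
Why: DDQ dehydrogenation of the 9,10-dihydrophenanthrene starts with hydride abstraction from C10, which is para-benzylic to the free C3 phenol, and loss of the C9 proton gives the phenanthrene under conditions too mild for the alkoxybenzylic ethano bridge.

**Step 20**
Reactants: 27 the bis-MOM phenanthrenol of step 19
Product: 28 target CNP0310669.0
Conditions: HCl (3 M aq.), MeOH/THF, 50 °C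
Reagents that add atoms: none
Why: Acid-catalysed acetal exchange cleaves both aryl MOM ethers, methanol taking up the formaldehyde unit as dimethoxymethane, while the aryl methyl ether and both aryl chlorides are stable.

**Compound list**

1 | 6-methoxy-1-tetralone | COc1ccc2C(=O)CCCc2c1 | starting material
2 | 7-bromo-6-methoxy-1-tetralone | COc1cc2CCCC(=O)c2cc1Br | intermediate
3 | 2-bromo-3-hydroxybenzaldehyde | O=Cc1cccc(O)c1Br | starting material
4 | 2-bromo-6-chloro-3-hydroxybenzaldehyde | O=Cc1c(Cl)ccc(O)c1Br | intermediate
5 | 2-bromo-6-chloro-3-(methoxymethoxy)benzaldehyde | COCOc1ccc(Cl)c(C=O)c1Br | intermediate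
6 | 2-bromo-4-chloro-3-ethenyl-1-(methoxymethoxy)benzene | COCOc1ccc(Cl)c(C=C)c1Br | intermediate
7 | 6-methoxy-7-(4,4,5,5-tetramethyl-1,3,2-dioxaborolan-2-yl)-1-tetralone | COc1cc2CCCC(=O)c2cc1B1OC(C)(C)C(C)(C)O1 | intermediate
8 | 7-[3-chloro-2-ethenyl-6-(methoxymethoxy)phenyl]-6-methoxy-3,4-dihydronaphthalen-1(2H)-one | COc1cc2CCCC(=O)c2cc1-c1c(OCOC)ccc(Cl)c1C=C | intermediate
9 | methyl 7-[3-chloro-2-ethenyl-6-(methoxymethoxy)phenyl]-6-methoxy-1-oxo-1,2,3,4-tetrahydronaphthalene-2-carboxylate (racemic) | COC(=O)C1CCc2cc(OC)c(cc2C1=O)-c1c(OCOC)ccc(Cl)c1C=C | intermediate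
10 | 2-hydroxyphenylacetic acid | OC(=O)Cc1ccccc1O | starting material
11 | 2-(5-bromo-2-hydroxyphenyl)acetic acid | OC(=O)Cc1cc(Br)ccc1O | intermediate
12 | 2-(5-bromo-2-hydroxyphenyl)-N-methoxy-N-methylacetamide | CON(C)C(=O)Cc1cc(Br)ccc1O | intermediate
13 | 2-[5-bromo-2-(methoxymethoxy)phenyl]-N-methoxy-N-methylacetamide | CON(C)C(=O)Cc1cc(Br)ccc1OCOC | intermediate
14 | E-stilbene from 9 and 13 (methyl keto ester, Weinreb amide; racemic) | COC(=O)C1CCc2cc(OC)c(cc2C1=O)-c1c(OCOC)ccc(Cl)c1/C=C/c1ccc(OCOC)c(CC(=O)N(C)OC)c1 | intermediate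
15 | bibenzyl methyl keto ester, the dihydro derivative of 14 (racemic) | COC(=O)C1CCc2cc(OC)c(cc2C1=O)-c1c(OCOC)ccc(Cl)c1CCc1ccc(OCOC)c(CC(=O)N(C)OC)c1 | intermediate
16 | bibenzyl prop-2-enyl keto ester, the allyl ester analogue of 15 (racemic) | C=CCOC(=O)C1CCc2cc(OC)c(cc2C1=O)-c1c(OCOC)ccc(Cl)c1CCc1ccc(OCOC)c(CC(=O)N(C)OC)c1 | intermediate
17 | open-chain vinyl ketone, 16 with CH2C(=O)CH=CH2 in place of the amide side chain (racemic) | C=CCOC(=O)C1CCc2cc(OC)c(cc2C1=O)-c1c(OCOC)ccc(Cl)c1CCc1ccc(OCOC)c(CC(=O)C=C)c1 | intermediate
18 | 16-membered macrocyclic 1,5-diketone with a prop-2-enyl carboxylate on C10a; bis-MOM (racemic) | COc1cc2CCC3(C(=O)OCC=C)CCC(=O)Cc4cc(ccc4OCOC)CCc4c(Cl)ccc(OCOC)c4-c1cc2C3=O | intermediate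
19 | 16-membered macrocyclic 1,5-diketone with a carboxylic acid on C10a; bis-MOM (racemic) | COc1cc2CCC3(C(O)=O)CCC(=O)Cc4cc(ccc4OCOC)CCc4c(Cl)ccc(OCOC)c4-c1cc2C3=O | intermediate
20 | 16-membered macrocyclic tetralone 1,5-diketone with C10a–H; bis-MOM (racemic) | COc1cc2CCC3CCC(=O)Cc4cc(ccc4OCOC)CCc4c(Cl)ccc(OCOC)c4-c1cc2C3=O | intermediate
21 | transannular ketol: C4–C4a bond formed, OH on C4a, H on C4 (diastereomer mixture) | COc1cc2CCC3CCC(=O)C4C3(O)c2cc1-c1c(OCOC)ccc(Cl)c1CCc1ccc(OCOC)c4c1 | intermediate
22 | macrocyclic 7-methoxy-1,9,10,10a-tetrahydrophenanthren-3(2H)-one, ring E on C4, ring D on C6; bis-MOM (racemic) | COc1cc2CCC3CCC(=O)C4=C3c2cc1-c1c(OCOC)ccc(Cl)c1CCc1ccc(OCOC)c4c1 | intermediate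
23 | 2-chloro derivative of 22 (diastereomer mixture) | COc1cc2CCC3CC(Cl)C(=O)C4=C3c2cc1-c1c(OCOC)ccc(Cl)c1CCc1ccc(OCOC)c4c1 | intermediate
24 | 2,2-dichloro derivative of 22 (racemic) | COc1cc2CCC3CC(Cl)(Cl)C(=O)C4=C3c2cc1-c1c(OCOC)ccc(Cl)c1CCc1ccc(OCOC)c4c1 | intermediate
25 | 2-chloro-9,10-dihydro-10aH-phenanthren-3-one (cross-conjugated dienone, C1=C2 and C4=C4a); bis-MOM (racemic) | COc1cc2CCC3C=C(Cl)C(=O)C4=C3c2cc1-c1c(OCOC)ccc(Cl)c1CCc1ccc(OCOC)c4c1 | intermediate
26 | macrocyclic 2-chloro-7-methoxy-9,10-dihydrophenanthren-3-ol; bis-MOM | COc1cc2CCc3cc(Cl)c(O)c4c3-c2cc1-c1c(OCOC)ccc(Cl)c1CCc1ccc(OCOC)c-4c1 | intermediate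
27 | macrocyclic 2-chloro-7-methoxyphenanthren-3-ol; bis-MOM | COc1cc2ccc3cc(Cl)c(O)c4c3c2cc1-c1c(OCOC)ccc(Cl)c1CCc1ccc(OCOC)c-4c1 | intermediate
28 | CNP0310669.0 | COc1cc2ccc3cc(Cl)c(O)c4c3c2cc1-c1c(O)ccc(Cl)c1CCc1ccc(O)c-4c1 | target

Total steps: 20. Longest linear sequence: 16 steps (from 3: steps 2–6 and 10–20).

**Steps most likely to fail**

Step 16 (key step). The C4 enolate may not reach the C4a carbonyl across the 16-membered ring, or the aldol addition may revert before ketol 21 dehydrates. The base may also open the ring by retro-Michael cleavage of C1–C10a or move the new double bond out of conjugation.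

Fallback (ring C first, macrocycle last): the route leaves at 9 and returns at 22.
- Bromide 13 would be vinylated (CH2=CHBF3K, PdCl2(dppf), Cs2CO3, THF/H2O, 80 °C) to N-methoxy-2-[5-ethenyl-2-(methoxymethoxy)phenyl]-N-methylacetamide F1.
- CH2=CHMgBr would convert this into 1-[5-ethenyl-2-(methoxymethoxy)phenyl]but-3-en-2-one F2.
- Intermolecular Michael addition of keto ester 9 to it (catalytic Cs2CO3, MeCN, 0 °C) should give the open-chain quaternary keto ester F3.
- Krapcho dealkoxycarbonylation (LiCl, wet DMSO, 140 °C) should give the open-chain 1,5-diketone F4.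
- An ordinary Robinson aldol condensation (KOH, MeOH, 60 °C) should give the tricyclic divinyl enone F5.
- Ring-closing metathesis of its two styrene units (second-generation Hoveyda–Grubbs catalyst, toluene, 80 °C, high dilution) would close the 12-membered ring as the macrocyclic stilbene enone F6.
- Diimide reduction as in step 11 would give 22.

Step 14. Intermolecular Michael addition (oligomers) may outrun ring closure even at high dilution. The aryl-substituted vinyl ketone 17 may also polymerize, or add liberated N,O-dimethylhydroxylamine, before it cyclizes.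

Fallback (intermolecular Michael addition, ring closure by metathesis at the ring D–ring E bridge): the route leaves at 9 and returns at 20.
- Keto ester 9 would be taken to the open-chain Michael adduct F3 as in the fallback for step 16 (through F1 and F2).
- Ring-closing metathesis of its two styrene units (second-generation Grubbs catalyst, CH2Cl2, 40 °C, 2 mM) is neutral, leaves the 1,5-diketone alone, and should give the 16-membered stilbene methyl keto ester F7.
- Diimide reduction would give the saturated macrocyclic methyl keto ester F8.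
- Krapcho dealkoxycarbonylation (LiCl, wet DMSO, 140 °C) would deliver 20.

Step 17. Chlorination may stop at monochloride 23 or scramble by proton exchange between enolates. Excess NCS may attack the electron-rich rings or, through the extended enolate, C4 or C10a.

Fallback (aromatize first, chlorinate second): the route leaves at 22 and returns at 26.
- Selenation of the kinetic enolate (LiN(SiMe3)2, then PhSeCl, THF, −78 °C) would give the 2-phenylselanyl ketone F9.
- Oxidation (H2O2, pyridine, CH2Cl2, 0 °C), with selenoxide syn-elimination and tautomerization, would give the unchlorinated macrocyclic 9,10-dihydrophenanthren-3-ol F10.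
- Chlorination of this free phenol (NCS, catalytic iPr2NH, toluene, 0 °C) can only go to C2, the one open ortho position, since the para position is the ring-fusion carbon C10a and the MOM-protected rings are much less reactive; this should give 26.

**Further compounds**

F1 | step 16 | N-methoxy-2-[5-ethenyl-2-(methoxymethoxy)phenyl]-N-methylacetamide | CON(C)C(=O)Cc1cc(C=C)ccc1OCOC
F2 | step 16 | 1-[5-ethenyl-2-(methoxymethoxy)phenyl]but-3-en-2-one | C=CC(=O)Cc1cc(C=C)ccc1OCOC
F3 | step 16 | methyl 7-[3-chloro-2-ethenyl-6-(methoxymethoxy)phenyl]-2-[4-[5-ethenyl-2-(methoxymethoxy)phenyl]-3-oxobutyl]-6-methoxy-1-oxo-1,2,3,4-tetrahydronaphthalene-2-carboxylate (racemic) | COC(=O)C1(CCC(=O)Cc2cc(C=C)ccc2OCOC)CCc2cc(OC)c(cc2C1=O)-c1c(OCOC)ccc(Cl)c1C=C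
F4 | step 16 | 7-[3-chloro-2-ethenyl-6-(methoxymethoxy)phenyl]-2-[4-[5-ethenyl-2-(methoxymethoxy)phenyl]-3-oxobutyl]-6-methoxy-3,4-dihydronaphthalen-1(2H)-one (racemic) | O=C1C(CCC(=O)Cc2cc(C=C)ccc2OCOC)CCc2cc(OC)c(cc12)-c1c(OCOC)ccc(Cl)c1C=C
F5 | step 16 | 6-[3-chloro-2-ethenyl-6-(methoxymethoxy)phenyl]-4-[5-ethenyl-2-(methoxymethoxy)phenyl]-7-methoxy-1,9,10,10a-tetrahydrophenanthren-3(2H)-one (racemic) | COc1cc2CCC3CCC(=O)C(c4cc(C=C)ccc4OCOC)=C3c2cc1-c1c(OCOC)ccc(Cl)c1C=C
F6 | step 16 | macrocyclic stilbene enone, 22 with CH=CH in place of the ethano bridge (racemic; alkene geometry as dictated by the ring) | COc1cc2CCC3CCC(=O)C4=C3c2cc1-c1c(OCOC)ccc(Cl)c1C=Cc1ccc(OCOC)c4c1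
F7 | step 14 | 16-membered stilbene methyl keto ester, 18 with CH=CH in place of the ethano bridge and CO2Me in place of the allyl ester (racemic; E/Z mixture) | COc1cc2CCC3(C(=O)OC)CCC(=O)Cc4cc(ccc4OCOC)C=Cc4c(Cl)ccc(OCOC)c4-c1cc2C3=O
F8 | step 14 | 16-membered macrocyclic methyl keto ester, the methyl ester analogue of 18 (racemic) | COc1cc2CCC3(C(=O)OC)CCC(=O)Cc4cc(ccc4OCOC)CCc4c(Cl)ccc(OCOC)c4-c1cc2C3=O
F9 | step 17 | 2-(phenylselanyl) derivative of 22 (diastereomer mixture) | COc1cc2CCC3CC([Se]c5ccccc5)C(=O)C4=C3c2cc1-c1c(OCOC)ccc(Cl)c1CCc1ccc(OCOC)c4c1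
F10 | step 17 | macrocyclic 7-methoxy-9,10-dihydrophenanthren-3-ol without the C2 chlorine; bis-MOM | COc1cc2CCc3ccc(O)c4c3-c2cc1-c1c(OCOC)ccc(Cl)c1CCc1ccc(OCOC)c-4c1
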